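**Decision.** Judge this row by where the reagent goes, not by how much product a flask could hold.

all flasks: partner 0.242 M; reagent 0.264 M; protic impurity 0.110 M; capture agent 0.0220 M; time 8.0 h

|  | substrate |
|---|---|
| amber | 0.0080 M |
| violet | 0.025 M |
| green | 0.080 M |
| teal | 0.20 M |
| grey | 0.60 M |

    substrate + reagent → open intermediate (k1 = 0.935 L mol⁻¹ h⁻¹)
    second intermediate + capture agent → trapped intermediate (k2 = 6.18 L mol⁻¹ h⁻¹)
    reagent + partner → second intermediate (k3 = 0.405 L mol⁻¹ h⁻¹)
    open intermediate + second intermediate → product (k4 = 0.243 L mol⁻¹ h⁻¹)
    reagent + protic impurity → quenched reagent (k5 = 20.0 L mol⁻¹ h⁻¹)

- "hardly changes" means that all values lie within two and a half points (for a concentration: within two and a half percent of the largest)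
- run time (amber): 8.0 h
- a step back or a flat step of under half a percent of the largest counts as no turn

* [product] at the end for amber, violet, green, teal, grey, in this order
* how that number moves from the first to the last of them (rises all the way / hardly changes / rises, then falls / falls all the way / falls, then rises)

**The surplus.** At grey's start, the protic impurity still takes reagent faster than substrate and partner together. At amber's start, it takes reagent 22 times faster than the partner does, with a half-life of 0.32 h. I therefore strike the impurity's charge from the reagent and keep a surplus of 0.154 M.

**The split.** Call the split, a selectivity factor, the rate constant of the substrate step times [substrate], over that of the partner step times [partner], at the charge. It tells how many parts of surplus go to substrate for each part that goes to the partner. Amber has 0.0763; grey has 5.72. Product forms at a rate that follows [open intermediate] times [second intermediate], so with the surplus fixed I reckon that rate highest at a split of one, which is [substrate] = 0.105 M. Amber's split stands below one and grey's above, so I commit to this shape: rises, then falls.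

**One number?** No: the split carries no time. The reagent's clock, total first-order loss times the run time, is 0.844 for amber and 5.27 for grey. I therefore expect amber's surplus to be unfinished at the reading, and I place the turn above 0.105 M.

**Forecast.** It gives 1.900 × 10⁻⁴ M, 5.800 × 10⁻⁴ M, 0.0016 M, 0.0021 M and 0.001 M, and the shape rises, then falls, on the ground that at high loading “the substrate takes most of the remaining reagent”.

**Result.** The flasks give 2.21 × 10⁻⁴ M, 6.50 × 10⁻⁴ M, 0.00171 M, 0.00285 M and 0.00277 M: rises, then falls, with the turn read at 0.33 M. The shape agrees, but at grey the forecast stands lower.

**Grey's reagent.** Grey's split of 5.72 assigns 0.0229 M of the surplus to the partner, and the partner spent by 8.00 h is 0.0241 M. The row's shape owes part of its form to two things acting together, the path from reagent to quenched reagent and the reading at 8.0 h rather than ten times later: from 0.00277 M, grey goes to 0.00760 M without that path and to 0.00707 M at the later reading. In amber the same pair acts, and the later reading is the larger effect: without the path amber reaches 4.95 × 10⁻⁴ M, but at the later reading 0.00574 M.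

(The constants used here belong to no real substance.)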